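**Strategy**

Ring C of moracin Q is a 5-substituted resorcinol: C1' is bonded to benzofuran C2 and C3' and C5' carry hydroxyls, the alternating pattern of a 1,3,5-tricarbonyl chain. The route therefore disconnects the C1'–C6' bond of ring C. In one operation, aqueous base folds a 1-(benzofuran-2-yl)hexane-1,3,5-trione by intramolecular aldol addition of its terminal methyl carbon to the C2-bound ketone, and dehydration and enolisation then deliver ring C with both hydroxyls free. The precursor is a fully substituted benzofuran (rings A and B) carrying the C5 methyl ether, a C6 benzyl ether, the C4 side-chain ketone masked as a dioxolane and the triketone chain on C2.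

Key step: step 10

Remark: compounds 1 and 3 are hydroquinones and are handled under argon in degassed solvents; alcohol 16 is racemic and its stereocentre is removed in step 7 (the target is achiral).

**Route**

Step 1
Reactants: 1 2,4,5-trihydroxybenzaldehyde; 2 benzyl bromide
Product: 3 4-(benzyloxy)-2,5-dihydroxybenzaldehyde
Conditions: BnBr (1.0 equiv), NaHCO3, DMF, 40 °C, Ar
Reagents that add atoms: benzyl bromide (2), BrCc1ccccc1
Why: Williamson ether synthesis in which NaHCO3 ionises only the 4-hydroxyl, the most acidic one because it is para to the formyl group, so that benzylation should stop at the 4-ether while the hydrogen-bonded 2-OH and the less acidic 5-OH stay free.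

Step 2
Reactants: 3 4-(benzyloxy)-2,5-dihydroxybenzaldehyde; 4 3-chloro-3-methylbut-1-yne
Product: 5 4-(benzyloxy)-2-hydroxy-5-[(2-methylbut-3-yn-2-yl)oxy]benzaldehyde
Conditions: K2CO3, KI (cat.), CuI (cat.), acetone, 55 °C, Ar
Reagents that add atoms: 3-chloro-3-methylbut-1-yne (4), C#CC(C)(C)Cl
Why: Copper-assisted Williamson-type O-alkylation with the tertiary propargylic chloride, in which the 5-hydroxyl should react because the 2-hydroxyl is tied up in a hydrogen bond to the formyl group and its phenoxide is delocalised into it.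

Step 3
Reactants: 5 4-(benzyloxy)-2-hydroxy-5-[(2-methylbut-3-yn-2-yl)oxy]benzaldehyde; 6 methyl bromoacetate
Product: 9 methyl 6-(benzyloxy)-5-[(2-methylbut-3-yn-2-yl)oxy]-1-benzofuran-2-carboxylate, via aryloxyacetate 7 (not isolated), via dihydrobenzofuranol aldol adduct 8 (not isolated)
Conditions: K2CO3, DMF, rt then 90 °C
Reagents that add atoms: methyl bromoacetate (6), COC(=O)CBr
Why: Rap–Stoermer-type benzofuran annulation in which Williamson O-alkylation of the salicylaldehyde hydroxyl gives 7, its ester enolate adds to the ortho formyl group (5-exo-trig aldol) to give 8, and loss of water aromatises the furan ring, 90 °C being below the range in which the propargyl aryl ether rearranges.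

Step 4
Reactants: 9 methyl 6-(benzyloxy)-5-[(2-methylbut-3-yn-2-yl)oxy]-1-benzofuran-2-carboxylate
Product: 10 methyl 6-(benzyloxy)-5-[(2-methylbut-3-en-2-yl)oxy]-1-benzofuran-2-carboxylate
Conditions: H2 (1 atm), Pd/CaCO3 poisoned with Pb(OAc)2 (Lindlar catalyst), quinoline, EtOAc, rt
Reagents that add atoms: none
Why: Lindlar semi-hydrogenation should stop at the alkene on the lead- and quinoline-poisoned catalyst, which leaves the benzyl ether, the ester and the aromatic benzofuran untouched.

Step 5
Reactants: 10 methyl 6-(benzyloxy)-5-[(2-methylbut-3-en-2-yl)oxy]-1-benzofuran-2-carboxylate; 11 iodomethane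
Product: 13 methyl 6-(benzyloxy)-5-methoxy-4-(3-methylbut-2-en-1-yl)-1-benzofuran-2-carboxylate, via C4-prenyl phenol 12 (not isolated)
Conditions: DMF, 130 °C, Ar; cool to rt; then K2CO3, MeI, rt
Reagents that add atoms: iodomethane (11), CI
Why: Aromatic Claisen rearrangement in which the [3,3]-sigmatropic shift of the 1,1-dimethylallyl ether delivers the allyl terminus to C4, the only free ortho position (C6 carries the benzyloxy group), so that the allyl unit is inverted to a prenyl group, and after tautomerisation the single free phenol of 12 is O-methylated in the same pot by a Williamson reaction.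

Step 6
Reactants: 13 methyl 6-(benzyloxy)-5-methoxy-4-(3-methylbut-2-en-1-yl)-1-benzofuran-2-carboxylate; 14 sodium perborate tetrahydrate
Product: 16 methyl 6-(benzyloxy)-4-(2-hydroxy-3-methylbutyl)-5-methoxy-1-benzofuran-2-carboxylate (racemic), via secondary alkylborane 15 (not isolated)
Conditions: BH3·THF (1.1 equiv), THF, 0 °C; then NaBO3·4H2O, H2O, rt
Reagents that add atoms: sodium perborate tetrahydrate (14), [Na+].[O-]B1OO1.O.O.O.O
Why: Hydroboration–oxidation in which borane adds its boron to the less substituted alkene carbon far faster at 0 °C than it reduces the aromatic methyl ester, and perborate oxidation with retention gives the secondary alcohol as a racemate, the new stereocentre being uncontrolled and removed in step 7.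

Step 7
Reactants: 16 methyl 6-(benzyloxy)-4-(2-hydroxy-3-methylbutyl)-5-methoxy-1-benzofuran-2-carboxylate (racemic)
Product: 17 methyl 6-(benzyloxy)-5-methoxy-4-(3-methyl-2-oxobutyl)-1-benzofuran-2-carboxylate
Conditions: Dess–Martin periodinane, CH2Cl2, rt
Reagents that add atoms: none
Why: Dess–Martin oxidation of a secondary alcohol to the ketone under neutral conditions that the benzofuran, the ethers and the ester tolerate.

Step 8
Reactants: 17 methyl 6-(benzyloxy)-5-methoxy-4-(3-methyl-2-oxobutyl)-1-benzofuran-2-carboxylate; 18 1,2-bis(trimethylsilyloxy)ethane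
Product: 19 methyl 6-(benzyloxy)-5-methoxy-4-{[2-(propan-2-yl)-1,3-dioxolan-2-yl]methyl}-1-benzofuran-2-carboxylate
Conditions: (TMSOCH2)2, TMSOTf (cat.), CH2Cl2, −78 → −20 °C; pyridine quench
Reagents that add atoms: 1,2-bis(trimethylsilyloxy)ethane (18), C[Si](C)(C)OCCO[Si](C)(C)C
Why: Ketalisation with the bis-silyl ether of ethylene glycol under TMSOTf catalysis is driven by formation of hexamethyldisiloxane and works on hindered ketones at low temperature with neither free diol nor water present, so the methyl ester cannot transesterify.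

Step 9
Reactants: 19 methyl 6-(benzyloxy)-5-methoxy-4-{[2-(propan-2-yl)-1,3-dioxolan-2-yl]methyl}-1-benzofuran-2-carboxylate; 20 pentane-2,4-dione
Product: 22 1-[6-(benzyloxy)-5-methoxy-4-{[2-(propan-2-yl)-1,3-dioxolan-2-yl]methyl}-1-benzofuran-2-yl]hexane-1,3,5-trione, via dilithiated pentane-2,4-dione 21 (not isolated)
Conditions: pentane-2,4-dione (3 equiv), LiN(iPr)2 (6 equiv), THF, 0 °C; then 19, 0 °C → rt; AcOH/H2O to pH 6, 0 °C
Reagents that add atoms: pentane-2,4-dione (20), CC(=O)CC(C)=O
Why: Claisen-type acylation of a β-diketone dianion in which the terminal carbanion of 21, its most nucleophilic site, attacks the non-enolisable ester, excess dianion absorbing the protons of the more acidic triketone product, while the dioxolane and the ethers are inert to the base.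

Step 10
Reactants: 22 1-[6-(benzyloxy)-5-methoxy-4-{[2-(propan-2-yl)-1,3-dioxolan-2-yl]methyl}-1-benzofuran-2-yl]hexane-1,3,5-trione
Product: 24 5-[6-(benzyloxy)-5-methoxy-4-{[2-(propan-2-yl)-1,3-dioxolan-2-yl]methyl}-1-benzofuran-2-yl]benzene-1,3-diol, via cyclic aldol adduct 23 (not isolated)
Conditions: 2 M aq. KOH–MeOH, degassed, Ar, rt; then AcOH to pH 6, 0 °C
Reagents that add atoms: none
Why: Hydroxide converts the triketone into its dienolate, whose terminal carbon C6 (the former methyl) adds to the C1 ketone attached to benzofuran C2 in an intramolecular aldol reaction, and β-elimination of water from adduct 23 followed by enolisation of the C3 and C5 carbonyls gives the aromatic ring, which makes the sequence irreversible. The closest known reaction type is the base-induced aldol cyclisation of 1-aryl-1,3,5-triketones, themselves made by acylating β-diketone dianions, to 5-arylresorcinols, the laboratory counterpart of the polyketide folding that builds the resorcinol ring of stilbenes. Ring C closes in a 6-(enolendo)-exo-trig mode, the enolate C5=C6 bond lying inside and the attacked C1=O bond outside the new six-membered ring. No stereocentre is formed, since adduct 23 is symmetric and is aromatised at once. The selectivity needed is carbon–carbon closure in preference to oxygen closure to the 2-methyl-6-aryl-4-pyranone and to hydroxide-induced retro-Claisen cleavage: strongly basic water keeps the chain as a polyanion in which oxygen attack is reversible while only the aldol path is drained by aromatisation, C6 to C1 is the only pairing that gives a six-membered carbocycle, the chain ends in a methyl ketone and not an ester so Claisen folding is excluded, and the dioxolane keeps the side-chain ketone from enolising or acting as an electrophile. Air is excluded because the resorcinolate product is oxidised easily in base.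

Step 11
Reactants: 24 5-[6-(benzyloxy)-5-methoxy-4-{[2-(propan-2-yl)-1,3-dioxolan-2-yl]methyl}-1-benzofuran-2-yl]benzene-1,3-diol; 25 water
Product: 27 moracin Q (1-[2-(3,5-dihydroxyphenyl)-6-hydroxy-5-methoxy-1-benzofuran-4-yl]-3-methylbutan-2-one), via debenzylated dioxolane 26 (not isolated)
Conditions: H2 (1 atm), 10% Pd/C, THF, rt; filter; then 1 M aq. HCl, rt
Reagents that add atoms: water (25), O
Why: Hydrogenolysis of the benzyl ether over Pd/C followed by acid-catalysed hydrolysis of the dioxolane (acetal cleavage) are orthogonal deprotections that should leave the 2-arylbenzofuran and the methyl ether untouched, and no stereocentre is present.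

**Compound list**

1 | 2,4,5-trihydroxybenzaldehyde | O=Cc1cc(O)c(O)cc1O | starting material
2 | benzyl bromide | BrCc1ccccc1 | starting material
3 | 4-(benzyloxy)-2,5-dihydroxybenzaldehyde | O=Cc1cc(O)c(OCc2ccccc2)cc1O | intermediate
4 | 3-chloro-3-methylbut-1-yne | C#CC(C)(C)Cl | starting material
5 | 4-(benzyloxy)-2-hydroxy-5-[(2-methylbut-3-yn-2-yl)oxy]benzaldehyde | O=Cc1cc(OC(C)(C)C#C)c(OCc2ccccc2)cc1O | intermediate
6 | methyl bromoacetate | COC(=O)CBr | starting material
7 | methyl 2-{5-(benzyloxy)-2-formyl-4-[(2-methylbut-3-yn-2-yl)oxy]phenoxy}acetate (not isolated) | COC(=O)COc1cc(OCc2ccccc2)c(OC(C)(C)C#C)cc1C=O | intermediate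
8 | methyl 6-(benzyloxy)-3-hydroxy-5-[(2-methylbut-3-yn-2-yl)oxy]-2,3-dihydro-1-benzofuran-2-carboxylate (racemic diastereomer mixture, not isolated) | COC(=O)C1Oc2cc(OCc3ccccc3)c(OC(C)(C)C#C)cc2C1O | intermediate
9 | methyl 6-(benzyloxy)-5-[(2-methylbut-3-yn-2-yl)oxy]-1-benzofuran-2-carboxylate | COC(=O)c1cc2cc(OC(C)(C)C#C)c(OCc3ccccc3)cc2o1 | intermediate
10 | methyl 6-(benzyloxy)-5-[(2-methylbut-3-en-2-yl)oxy]-1-benzofuran-2-carboxylate | COC(=O)c1cc2cc(OC(C)(C)C=C)c(OCc3ccccc3)cc2o1 | intermediate
11 | iodomethane | CI | starting material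
12 | methyl 6-(benzyloxy)-5-hydroxy-4-(3-methylbut-2-en-1-yl)-1-benzofuran-2-carboxylate (not isolated) | COC(=O)c1cc2c(CC=C(C)C)c(O)c(OCc3ccccc3)cc2o1 | intermediate
13 | methyl 6-(benzyloxy)-5-methoxy-4-(3-methylbut-2-en-1-yl)-1-benzofuran-2-carboxylate | COC(=O)c1cc2c(CC=C(C)C)c(OC)c(OCc3ccccc3)cc2o1 | intermediate
14 | sodium perborate tetrahydrate | [Na+].[O-]B1OO1.O.O.O.O | starting material
15 | methyl 6-(benzyloxy)-4-(2-boranyl-3-methylbutyl)-5-methoxy-1-benzofuran-2-carboxylate (racemic, drawn as the monoalkylborane, not isolated) | COC(=O)c1cc2c(CC(B)C(C)C)c(OC)c(OCc3ccccc3)cc2o1 | intermediate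
16 | methyl 6-(benzyloxy)-4-(2-hydroxy-3-methylbutyl)-5-methoxy-1-benzofuran-2-carboxylate (racemic) | COC(=O)c1cc2c(CC(O)C(C)C)c(OC)c(OCc3ccccc3)cc2o1 | intermediate
17 | methyl 6-(benzyloxy)-5-methoxy-4-(3-methyl-2-oxobutyl)-1-benzofuran-2-carboxylate | COC(=O)c1cc2c(CC(=O)C(C)C)c(OC)c(OCc3ccccc3)cc2o1 | intermediate
18 | 1,2-bis(trimethylsilyloxy)ethane | C[Si](C)(C)OCCO[Si](C)(C)C | starting material
19 | methyl 6-(benzyloxy)-5-methoxy-4-{[2-(propan-2-yl)-1,3-dioxolan-2-yl]methyl}-1-benzofuran-2-carboxylate | COC(=O)c1cc2c(CC3(C(C)C)OCCO3)c(OC)c(OCc3ccccc3)cc2o1 | intermediate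
20 | pentane-2,4-dione | CC(=O)CC(C)=O | starting material
21 | dilithium dienolate of pentane-2,4-dione (not isolated) | [Li+].[Li+].C=C([O-])C=C(C)[O-] | intermediate
22 | 1-[6-(benzyloxy)-5-methoxy-4-{[2-(propan-2-yl)-1,3-dioxolan-2-yl]methyl}-1-benzofuran-2-yl]hexane-1,3,5-trione | CC(=O)CC(=O)CC(=O)c1cc2c(CC3(C(C)C)OCCO3)c(OC)c(OCc3ccccc3)cc2o1 | intermediate
23 | 5-[6-(benzyloxy)-5-methoxy-4-{[2-(propan-2-yl)-1,3-dioxolan-2-yl]methyl}-1-benzofuran-2-yl]-5-hydroxycyclohexane-1,3-dione (not isolated) | O=C1CC(=O)CC(O)(c2cc3c(CC4(C(C)C)OCCO4)c(OC)c(OCc4ccccc4)cc3o2)C1 | intermediate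
24 | 5-[6-(benzyloxy)-5-methoxy-4-{[2-(propan-2-yl)-1,3-dioxolan-2-yl]methyl}-1-benzofuran-2-yl]benzene-1,3-diol | Oc1cc(O)cc(-c2cc3c(CC4(C(C)C)OCCO4)c(OC)c(OCc4ccccc4)cc3o2)c1 | intermediate
25 | water | O | starting material
26 | 5-[6-hydroxy-5-methoxy-4-{[2-(propan-2-yl)-1,3-dioxolan-2-yl]methyl}-1-benzofuran-2-yl]benzene-1,3-diol (not isolated) | COc1c(O)cc2oc(-c3cc(O)cc(O)c3)cc2c1CC1(C(C)C)OCCO1 | intermediate
27 | moracin Q, 1-[2-(3,5-dihydroxyphenyl)-6-hydroxy-5-methoxy-1-benzofuran-4-yl]-3-methylbutan-2-one | COc1c(O)cc2oc(-c3cc(O)cc(O)c3)cc2c1CC(=O)C(C)C | target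

**Summary**

Total step count: 11. Longest linear sequence: 11 steps (1 to 27).

Steps most likely to fail:

1. Step 10. Oxygen closure to the 4-pyranone or hydroxide-induced retro-Claisen cleavage of the chain may outrun the carbon–carbon aldol closure. The fallback gives up the aldol folding and joins ring C as a ready-made arene. It sets out from 19, which is saponified (LiOH, THF/H2O, citric acid work-up) to 6-(benzyloxy)-5-methoxy-4-{[2-(propan-2-yl)-1,3-dioxolan-2-yl]methyl}-1-benzofuran-2-carboxylic acid F1. Decarboxylative cross-coupling of this heteroaryl acid with commercial 1-bromo-3,5-bis(benzyloxy)benzene (Brc1cc(OCc2ccccc2)cc(OCc2ccccc2)c1), using the zerovalent palladium complex Pd[P(t-Bu)3]2, Cs2CO3 and n-Bu4NCl in DMF at 170 °C, should give 2-({6-(benzyloxy)-2-[3,5-bis(benzyloxy)phenyl]-5-methoxy-1-benzofuran-4-yl}methyl)-2-(propan-2-yl)-1,3-dioxolane F2. Under the conditions of step 11 all three benzyl ethers and the dioxolane are removed, so the fallback comes back to the route at 27.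

2. Step 9. Proton transfer from the triketone product (or from unreacted diketone) may quench the dianion before acylation is complete. The fallback builds the chain in two carbon–carbon bond formations with the roles of the partners reversed. It sets out from 19, which undergoes a crossed Claisen condensation with the lithium enolate of acetone (acetone, LiN(iPr)2, THF, −78 → 0 °C) to give 1-[6-(benzyloxy)-5-methoxy-4-{[2-(propan-2-yl)-1,3-dioxolan-2-yl]methyl}-1-benzofuran-2-yl]butane-1,3-dione F3. Its dianion (LiN(iPr)2, 2.2 equiv, THF) is acetylated at the terminal methyl carbon with N-methoxy-N-methylacetamide, and the fallback comes back to the route at 22.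

3. Step 6. Borane may reduce the methyl ester, or add only sluggishly to the hindered trisubstituted alkene. The fallback avoids hydride reagents. It sets out from 13, which is epoxidised (mCPBA, NaHCO3, CH2Cl2, 0 °C) to methyl 6-(benzyloxy)-4-[(3,3-dimethyloxiran-2-yl)methyl]-5-methoxy-1-benzofuran-2-carboxylate F4 (racemic). A Meinwald rearrangement (BF3·OEt2, CH2Cl2, −78 °C) opens the epoxide at the tertiary carbon, and a 1,2-hydride shift should give the isopropyl ketone directly, so the fallback comes back to the route at 17 and bypasses 16.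

**Further compounds**

F1 | step 10 | 6-(benzyloxy)-5-methoxy-4-{[2-(propan-2-yl)-1,3-dioxolan-2-yl]methyl}-1-benzofuran-2-carboxylic acid | OC(=O)c1cc2c(CC3(C(C)C)OCCO3)c(OC)c(OCc3ccccc3)cc2o1
F2 | step 10 | 2-({6-(benzyloxy)-2-[3,5-bis(benzyloxy)phenyl]-5-methoxy-1-benzofuran-4-yl}methyl)-2-(propan-2-yl)-1,3-dioxolane | COc1c(OCc2ccccc2)cc2oc(-c3cc(OCc4ccccc4)cc(OCc4ccccc4)c3)cc2c1CC1(C(C)C)OCCO1
F3 | step 9 | 1-[6-(benzyloxy)-5-methoxy-4-{[2-(propan-2-yl)-1,3-dioxolan-2-yl]methyl}-1-benzofuran-2-yl]butane-1,3-dione | CC(=O)CC(=O)c1cc2c(CC3(C(C)C)OCCO3)c(OC)c(OCc3ccccc3)cc2o1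
F4 | step 6 | methyl 6-(benzyloxy)-4-[(3,3-dimethyloxiran-2-yl)methyl]-5-methoxy-1-benzofuran-2-carboxylate (racemic) | COC(=O)c1cc2c(CC3OC3(C)C)c(OC)c(OCc3ccccc3)cc2o1
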